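The earlier runs and the new flask are simulated on assumed constants.

Per hour, as fractions of the Z charged: that is the unit in which we decide whether the flask at 1.10 equiv of E is stopped at 10 h or left until 20 h.

| flask | Z | E | remark | time |
|---|---|---|---|---|
| green | 0.10 M | 0.74 equiv | run made earlier |  |
| violet | 0.10 M | 1.7 equiv | run made earlier |  |
| north-east | 0.10 M | 1.10 equiv |  | 10 h |
| north | 0.10 M | 1.10 equiv |  | 20 h |

| run | time / h | D / % | Q / % | J / % | Z / % |
|---|---|---|---|---|---|
| green | 1.50 | 0.7 | 10.8 | 0.4 | 65.6 |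
| green | 3.00 | 3.8 | 16.4 | 2.2 | 57.6 |
| green | 5.00 | 7.3 | 19.8 | 6.9 | 48.7 |
| green | 6.00 | 9.0 | 20.2 | 9.6 | 45.0 |
| green | 8.00 | 13.0 | 20.6 | 15.6 | 37.8 |
| green | 10.0 | 14.6 | 20.5 | 21.4 | 32.2 |
| green | 12.0 | 17.1 | 20.0 | 25.8 | 27.3 |
| violet | 1.50 | 2.3 | 9.4 | 0.5 | 65.9 |
| violet | 3.00 | 8.1 | 12.7 | 1.6 | 57.7 |
| violet | 5.00 | 14.4 | 14.5 | 4.7 | 48.7 |
| violet | 6.00 | 18.1 | 15.8 | 5.9 | 44.8 |
| violet | 8.00 | 23.4 | 15.7 | 9.7 | 38.1 |
| violet | 10.0 | 27.8 | 15.6 | 12.7 | 32.6 |
| violet | 12.0 | 31.3 | 15.3 | 15.8 | 28.2 |

(standard deviation of a reading: 0.3 percentage points)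

- percentages count the Z that a species holds: one J counts as two
- a reading of Z is of its free form alone

1. which of these there is most of at the end, counted by the Z in it, north-east (Z / D / J / Q)
2. which of these there is most of at the end, counted by the Z in it, north (Z / D / J / Q)
3. the largest of these amounts at the end, in percent of the Z charged, north-east
4. the largest of these amounts at the end, in percent of the Z charged, north

Z comes first. At 10.0 h the green run reads 32.2% and the violet run 32.6%, so we put north-east at their mean, 32.4%. The other species we place 0.375 of the way from green to violet, by equivalents of E: D 19.6%, Q 18.7%, J 18.1%. So Z stands above each of them.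

North turns on J. From 8.00 h to 12.0 h, J's gain per hour over the square of Q reads 0.607 h⁻¹ in green and 0.627 h⁻¹ in violet, although E differs between them. We call this ratio, read from scattered readings with amounts as fractions of the Z charged and J counted by the Z it holds, the pairing constant; a gain in J that goes with the square of Q points to a step second order in Q. At 12.0 h we interpolate J to 22.1% and Q to 18.2%.

J at the end = J now + pairing constant × Q squared × hours

First round, Q held at 18.2%: J = 38.2%

Second round, Q sinking at green's pace, mean 17.6%: J = 37.2%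

Z, falling at 0.0830 h⁻¹ in green, reaches 14.1% in north. D, carried on at its interpolated pace, reaches 33.5%. So we expect J to hold more than either.

The forecast says Z at 32.4% for north-east and J at 35.5% for north, the latter with a caution: “J leads, though with less certainty”. Its J stands below our 37.2%.

The flask gives Z at 32.4% in north-east and J at 36.7% in north.

    Z → Q (k = 0.110 h⁻¹)
    E + Q → D (k = 2.10 M⁻¹ h⁻¹)
    2 Q → J (k = 3.40 M⁻¹ h⁻¹)
    E → X (k = 0.0730 h⁻¹)
    Z ⇌ G (K = 0.330, k = 0.630 h⁻¹)

The same reckoning goes to the neighbouring flask, north-east left until 15 h. From 12.0 h, with Q sinking at green's pace to a mean of 18.0%, the pairing constant gives J = 28.0%. In that flask J stands at 28.0%, more than the 21.6% of Z.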